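The route rests on one disconnection: the 9α-oxygen and C13 of the side chain are 1,4-related through C11–C12 (O–C9–C11–C12–C13), so the tertiary carbinol and its chain are taken back to a γ-lactone spiro-fused to ring B at C9. A Mn(OAc)3 radical annulation of acetic acid on an exocyclic C9=C11 alkene should form C11–C12, C9–O and the C9 stereocentre in one operation. Its precursor is the 3β-acetoxy-4,4,8α,10β-tetramethyl-9-methylene trans-decalin, built from (R)-carvone by two enolate alkylations and an iron-hydride radical closure of ring A. The lactone carbonyl (C13) then carries the butenolide.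

Key step: step 8

Remarks on the chemistry:
- Labdane numbering is used throughout (ring carbons C1–C10, side chain C11–C16).
- Compound 4 is carried as a mixture of C6 epimers, because that centre is planarised again in step 2.
- Stannane 18 is assumed to be purchasable; otherwise it is one step from benzyl chloromethyl ether and Bu3SnLi.
- The γ-hydroxy ketones 19–21 are drawn open-chain; they equilibrate with their 9,13-hemiketals.
- The C3 acetate is kept through the key step because it is inert to trivalent manganese in hot acetic acid; it is deliberately given up in step 9 and put back in step 10, before the ylide step, so that no free C3 hydroxyl meets the ketenylidene ylide.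

Step 1
Reactants: 1 (R)-carvone; 2 iodomethane
Product: 4 6-methylcarvone (both C6 epimers), via lithium dienolate 3 (not isolated)
Conditions: LiN(iPr)2 (1.05 equiv), THF, −78 °C; then MeI, −78 → 0 °C
Reagents that add atoms: iodomethane, CI
Why: Kinetic deprotonation of the enone at the α′ carbon C6 and SN2 methylation of the cross-conjugated lithium dienolate (enolate alkylation); the new centre is not controlled and need not be.

Step 2
Reactants: 4 6-methylcarvone; 5 propargyl bromide
Product: 7 6-methyl-6-propargylcarvone (propargyl trans to isopropenyl), via lithium enolate 6 (not isolated)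
Conditions: LiN(iPr)2 (1.1 equiv), THF, −78 °C; then propargyl bromide, DMPU, −78 °C → rt
Reagents that add atoms: propargyl bromide, BrCC#C
Why: Enolate alkylation in which the tetrasubstituted lithium enolate takes the reactive propargylic halide on the face anti to the neighbouring isopropenyl group, so that the chain ends trans to it and the methyl cis, which is the C10 configuration of the target; a halide cannot enter the double Michael pathway that acrylic acceptors open with this dienolate.

Step 3
Reactants: 7 6-methyl-6-propargylcarvone
Product: 8 6-methyl-6-(3-oxopropyl)carvone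
Conditions: CpRuCl(Ph2PCH2PPh2) (2 mol %), iPrOH/H2O, 100 °C
Reagents that add atoms: water, O
Why: Ruthenium-vinylidene anti-Markovnikov hydration of a terminal alkyne should give the aldehyde and not the methyl ketone, under neutral conditions that leave the enone and the isopropenyl group untouched.

Step 4
Reactants: 8 6-methyl-6-(3-oxopropyl)carvone
Product: 9 3β-hydroxy-4,4,8,10β-tetramethyl-5α-decal-7-en-9-one
Conditions: Fe(acac)3 (30 mol %), PhSiH3 (2.5 equiv), EtOH/HOCH2CH2OH (5:1), 60 °C, degassed, dilute
Reagents that add atoms: none
Why: Hydrogen atom transfer from the iron hydride to the isopropenyl CH2 gives the tertiary C4 radical, which closes ring A on the aldehyde carbon (6-exo radical cyclisation onto a carbonyl group, a reductive alkene–carbonyl cyclisation of the Bonjoch–Bradshaw type) and sets the gem-dimethyl group; the trans fusion is fixed by C5 and C10, and the new C3 centre should prefer the equatorial 3β-oxygen of the chair transition state, clear of the axial hydrogens at C1 and C5.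

Step 5
Reactants: 9 3β-hydroxy-4,4,8,10β-tetramethyl-5α-decal-7-en-9-one
Product: 11 3β-hydroxy-4,4,8α,10β-tetramethyl-5α-decalin-9-one, via 8β-methyl ketone 10 (not isolated)
Conditions: H2 (1 atm), Pd/C (10% palladium on carbon), EtOAc, rt; filter; then NaOMe (0.3 equiv), MeOH, rt
Reagents that add atoms: none
Why: Heterogeneous hydrogenation saturates the only C=C bond, most likely from the α face away from the 10β-methyl, and methoxide-mediated enolisation then moves the C8 methyl to the equatorial 8α position, out of the 1,3-diaxial contact with the 10β-methyl (thermodynamic epimerisation, C10 being quaternary).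

Step 6
Reactants: 11 3β-hydroxy-4,4,8α,10β-tetramethyl-5α-decalin-9-one; 12 acetic anhydride
Product: 13 3β-acetoxy-4,4,8α,10β-tetramethyl-5α-decalin-9-one
Conditions: Ac2O, pyridine, DMAP (cat.), CH2Cl2, rt
Reagents that add atoms: acetic anhydride, CC(=O)OC(C)=O
Why: DMAP-catalysed O-acetylation of the only hydroxyl group; the C8 centre is already at its thermodynamic configuration and cannot be harmed by the mild base.

Step 7
Reactants: 13 3β-acetoxy-4,4,8α,10β-tetramethyl-5α-decalin-9-one; 14 dibromomethane
Product: 15 3β-acetoxy-4,4,8α,10β-tetramethyl-9-methylene-5α-decalin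
Conditions: Zn dust, CH2Br2, TiCl4, THF/CH2Cl2, 0 °C → rt
Reagents that add atoms: dibromomethane, BrCBr
Why: Takai–Lombardo methylenation with a non-basic titanium–zinc methylene reagent, which is known to convert hindered, enolisable ketones without epimerisation and to leave esters alone, so that the 8α-methyl and the acetate survive.

Step 8
Reactants: 15 3β-acetoxy-4,4,8α,10β-tetramethyl-9-methylene-5α-decalin; 16 acetic acid
Product: 17 3β-acetoxy-9α,13-spiro-γ-lactone (15,16-dinor-labdan-13,9α-olide)
Conditions: Mn(OAc)3·2H2O (2.5 equiv), KOAc, glacial AcOH, reflux, N2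
Reagents that add atoms: acetic acid, CC(=O)O
Why: The oxo-centred Mn(OAc)3 cluster enolises a bound acetate and releases the carboxymethyl radical, which adds to the unhindered CH2 terminus C11 of the 1,1-disubstituted alkene to give the tertiary C9 radical; a second equivalent of trivalent manganese oxidises this radical and the tethered carboxylate closes on C9, so that C11–C12 and C9–O are made in one flask. The closest known reaction is the Mn(OAc)3 γ-lactone annulation of alkenes with acetic acid (Heiba–Dessau and Bush–Finkbeiner), well documented for methylenecycloalkanes. The lactone ring closes by attack of the carboxylate oxygen on the trigonal cationic C9, a favoured five-membered closure in which the carboxyl C=O stays outside the ring, and the step as a whole is a formal [3+2] radical–polar crossover annulation. The new C9 stereocentre is controlled by the ring B chair: the oxygen enters along the axial α trajectory, anti to the axial 10β-methyl that screens the β face, which leaves C11 equatorial. The step needs radical attack at C11 only (secured by the terminal CH2 and the tertiary radical it produces), capture at C9 faster than a shift of the C8 hydrogen or the C10 methyl or loss of a proton (secured by the intramolecular carboxylate and the acetate buffer), and an otherwise inert substrate (the C3 acetate and the saturated skeleton offer no competing enolisable or oxidisable site).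

Step 9
Reactants: 17 3β-acetoxy-9α,13-spiro-γ-lactone; 18 tributyl[(benzyloxy)methyl]stannane
Product: 19 16-benzyloxy-3β,9α-dihydroxy-14,15-dinor-labdan-13-one
Conditions: 18 (4.5 equiv), nBuLi (4.4 equiv), THF, −78 °C, 15 min; then 17 in THF, −78 °C; aq NH4Cl
Reagents that add atoms: tributyl[(benzyloxy)methyl]stannane, CCCC[Sn](CCCC)(CCCC)COCc1ccccc1
Why: Tin–lithium exchange gives the α-alkoxy organolithium, which should add once to the γ-lactone (nucleophilic acyl addition arrested at the chelated lithium lactolate, as with sugar lactones) and open to the hydroxy ketone only on work-up, while the surplus reagent removes the C3 acetate by double addition; any acetate that survives converges on 20 in step 10.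

Step 10
Reactants: 19 16-benzyloxy-3β,9α-dihydroxy-14,15-dinor-labdan-13-one; 12 acetic anhydride
Product: 20 3β-acetoxy-16-benzyloxy-9α-hydroxy-14,15-dinor-labdan-13-one
Conditions: Ac2O (1.5 equiv), pyridine, DMAP (cat.), CH2Cl2, 0 °C → rt
Reagents that add atoms: acetic anhydride, CC(=O)OC(C)=O
Why: Selective O-acetylation of the secondary equatorial 3β-hydroxyl, because the 9α-hydroxyl is tertiary and axial (or tied up as the equally hindered hemiketal hydroxyl) and does not acylate under these conditions.

Step 11
Reactants: 20 3β-acetoxy-16-benzyloxy-9α-hydroxy-14,15-dinor-labdan-13-one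
Product: 21 3β-acetoxy-9α,16-dihydroxy-14,15-dinor-labdan-13-one
Conditions: H2 (1 atm), Pd/C (10% palladium on carbon), EtOAc, rt
Reagents that add atoms: none
Why: Hydrogenolysis of the benzyl ether, clean here because the molecule holds no C=C bond at this stage and neither the ketone nor the acetate is reduced under one atmosphere of hydrogen.

Step 12
Reactants: 21 3β-acetoxy-9α,16-dihydroxy-14,15-dinor-labdan-13-one; 22 (triphenylphosphoranylidene)ketene
Product: 24 3β-acetoxy-9α-hydroxy-labd-13-en-15,16-olide (the target), via ester ylide 23 (not isolated)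
Conditions: Ph3P=C=C=O (1.2 equiv), toluene, 90 °C
Reagents that add atoms: (triphenylphosphoranylidene)ketene, O=C=C=P(c1ccccc1)(c1ccccc1)c1ccccc1
Why: Bestmann butenolide synthesis, in which the primary hydroxyl of the α-ketol adds across the ketene C=C bond to give a stabilised acyl ylide that closes on the C13 ketone by intramolecular Wittig reaction, as in cardenolide syntheses from 21-hydroxy-20-ketones that carry a free tertiary hydroxyl and an acetate; the neutral conditions should spare the acetate and avoid conjugate addition of the 9α-hydroxyl.

Compound list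
1 | (R)-carvone | CC1=CC[C@H](CC1=O)C(C)=C | starting material
2 | iodomethane | CI | starting material
3 | lithium α′-dienolate of (R)-carvone (O–Li on C1, C1=C6 and C2=C3) | CC1=CC[C@H](C=C1O[Li])C(C)=C | intermediate
4 | 6-methylcarvone, 2,6-dimethyl-5-isopropenylcyclohex-2-en-1-one, C5 as in 1, both C6 epimers | CC1=CC[C@H](C(C)C1=O)C(C)=C | intermediate
5 | propargyl bromide (3-bromoprop-1-yne) | BrCC#C | starting material
6 | lithium enolate of 4 (tetrasubstituted C1=C6) | CC1=CC[C@H](C(C)=C1O[Li])C(C)=C | intermediate
7 | 6-methyl-6-propargylcarvone; propargyl trans and methyl cis to the isopropenyl group | C#CC[C@@]1(C)[C@@H](CC=C(C)C1=O)C(C)=C | intermediate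
8 | 6-methyl-6-(3-oxopropyl)carvone, same configuration as 7 | O=CCC[C@@]1(C)[C@@H](CC=C(C)C1=O)C(C)=C | intermediate
9 | 3β-hydroxy-4,4,8,10β-tetramethyl-5α-decal-7-en-9-one (trans-fused) | O[C@H]1CC[C@@]2(C)[C@@H](CC=C(C)C2=O)C1(C)C | intermediate
10 | 3β-hydroxy-4,4,8β,10β-tetramethyl-5α-decalin-9-one (axial 8-methyl) | O[C@H]1CC[C@@]2(C)[C@@H](CC[C@H](C)C2=O)C1(C)C | intermediate
11 | 3β-hydroxy-4,4,8α,10β-tetramethyl-5α-decalin-9-one (equatorial 8-methyl) | O[C@H]1CC[C@@]2(C)[C@@H](CC[C@@H](C)C2=O)C1(C)C | intermediate
12 | acetic anhydride | CC(=O)OC(C)=O | starting material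
13 | 3β-acetoxy-4,4,8α,10β-tetramethyl-5α-decalin-9-one | CC(=O)O[C@H]1CC[C@@]2(C)[C@@H](CC[C@@H](C)C2=O)C1(C)C | intermediate
14 | dibromomethane | BrCBr | starting material
15 | 3β-acetoxy-4,4,8α,10β-tetramethyl-9-methylene-5α-decalin (key-step precursor) | CC(=O)O[C@H]1CC[C@@]2(C)[C@@H](CC[C@@H](C)C2=C)C1(C)C | intermediate
16 | acetic acid | CC(=O)O | starting material
17 | 3β-acetoxy-9α,13-spiro-γ-lactone: lactone oxygen axial (α) on C9, C11 equatorial (β), carbonyl at C13 | CC(=O)O[C@H]1CC[C@@]2(C)[C@@H](CC[C@@H](C)[C@]23CCC(=O)O3)C1(C)C | intermediate
18 | tributyl[(benzyloxy)methyl]stannane | CCCC[Sn](CCCC)(CCCC)COCc1ccccc1 | starting material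
19 | 16-benzyloxy-3β,9α-dihydroxy-14,15-dinor-labdan-13-one (with its 9,13-hemiketal) | O[C@H]1CC[C@@]2(C)[C@@H](CC[C@@H](C)[C@]2(O)CCC(=O)COCc2ccccc2)C1(C)C | intermediate
20 | 3β-acetoxy-16-benzyloxy-9α-hydroxy-14,15-dinor-labdan-13-one | CC(=O)O[C@H]1CC[C@@]2(C)[C@@H](CC[C@@H](C)[C@]2(O)CCC(=O)COCc2ccccc2)C1(C)C | intermediate
21 | 3β-acetoxy-9α,16-dihydroxy-14,15-dinor-labdan-13-one (α-ketol) | CC(=O)O[C@H]1CC[C@@]2(C)[C@@H](CC[C@@H](C)[C@]2(O)CCC(=O)CO)C1(C)C | intermediate
22 | (triphenylphosphoranylidene)ketene | O=C=C=P(c1ccccc1)(c1ccccc1)c1ccccc1 | starting material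
23 | 16-O-[(triphenylphosphoranylidene)acetyl] ester of 21 | CC(=O)O[C@H]1CC[C@@]2(C)[C@@H](CC[C@@H](C)[C@]2(O)CCC(=O)COC(=O)C=P(c2ccccc2)(c2ccccc2)c2ccccc2)C1(C)C | intermediate
24 | 3β-acetoxy-9α-hydroxy-labd-13-en-15,16-olide (8α-methyl, 5α-H, 10β-methyl) | CC(=O)O[C@H]1CC[C@@]2(C)[C@@H](CC[C@@H](C)[C@]2(O)CCC2=CC(=O)OC2)C1(C)C | target

Total step count: 12
Longest linear sequence: 12 steps, from (R)-carvone 1 to 24

Steps most likely to fail

Step 8. The C9 cation may be lost to a shift of the C8 hydrogen or the 10β-methyl, or to loss of a proton, before the carboxylate closes; the exocyclic alkene may also migrate into the ring in hot acid, or the oxygen may close on the β face. The fallback sets out from 15 and comes back at 17, making the same two bonds by polar steps. Epoxidation of 15 with mCPBA/NaHCO3 in CH2Cl2 should take place on the α face, anti to the 10β-methyl, and give the 9α,11-epoxide F1. Sodium diethyl malonate in refluxing EtOH (NaOEt) should open F1 at the CH2 carbon C11; the C9 alkoxide lactonises and ethoxide removes the acetate, giving the 12-ethoxycarbonyl 3β-hydroxy spiro-lactone F2. Saponification with aq NaOH, acidification and heating in toluene decarboxylate and relactonise to the 3β-hydroxy spiro-lactone F3. Ac2O/pyridine then returns 17.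

Step 4. The tertiary radical may be reduced without ring closure, the alkoxy radical may reopen, or the facial preference at C3 may be weak. The fallback sets out from 8 and comes back at 9, closing ring A on a nitrile and setting C3 by hydride reduction. Aldehyde 8 is condensed with NH2OH·HCl/NaOAc in EtOH at 0 °C, at the aldehyde only, to the aldoxime F4. Dehydration with (CF3CO)2O/pyridine gives the nitrile F5. Fe(acac)3/PhSiH3 in EtOH at 60 °C should close the C4 radical on the nitrile carbon, and the imine is hydrolysed on acidic work-up to the 3,9-dione F6. NaBH4 in MeOH at −20 °C should reduce only the saturated C3 ketone, by axial hydride delivery from the α face as in 4,4-dimethyl-3-keto terpenoids, and leave the hindered conjugated C9 carbonyl. The same dione is reached by Dess–Martin oxidation of any C3 epimer mixture from step 4.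

Step 9. The lactolate may open in the flask and take a second organolithium, the lactone may be enolised, or the acetate may be removed only in part. The fallback sets out from 17 and comes back at 19, with the chelated N-methoxy-N-methylamide as the stop against over-addition. Me(MeO)NH·HCl/AlMe3 in CH2Cl2 (0 °C → rt, excess) should open the lactone, as it does with sclareolide, and aminolyse the acetate, giving the 3β,9α-dihydroxy N-methoxy-N-methylamide F7, which is used crude. Benzyloxymethyllithium (from 18 and nBuLi, 3.5 equiv, two of them taken by the hydroxyl groups) in THF at −78 °C then adds once and gives 19 on work-up.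

Further compounds
F1 | step 8 | 3β-acetoxy-9α,11-epoxy-4,4,8α,10β-tetramethyl-5α-decalin (spiro-epoxide, oxygen α) | CC(=O)O[C@H]1CC[C@@]2(C)[C@@H](CC[C@@H](C)[C@]23CO3)C1(C)C
F2 | step 8 | 12-ethoxycarbonyl 3β-hydroxy-9α,13-spiro-γ-lactone (C12 epimers) | O[C@H]1CC[C@@]2(C)[C@@H](CC[C@@H](C)[C@]23CC(C(=O)OCC)C(=O)O3)C1(C)C
F3 | step 8 | 3β-hydroxy-9α,13-spiro-γ-lactone | O[C@H]1CC[C@@]2(C)[C@@H](CC[C@@H](C)[C@]23CCC(=O)O3)C1(C)C
F4 | step 4 | aldoxime of 8 (E/Z mixture) | ON=CCC[C@@]1(C)[C@@H](CC=C(C)C1=O)C(C)=C
F5 | step 4 | 6-(2-cyanoethyl)-6-methylcarvone, configuration as in 8 | N#CCC[C@@]1(C)[C@@H](CC=C(C)C1=O)C(C)=C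
F6 | step 4 | 4,4,8,10β-tetramethyl-5α-decal-7-ene-3,9-dione | O=C1CC[C@@]2(C)[C@@H](CC=C(C)C2=O)C1(C)C
F7 | step 9 | 3β,9α-dihydroxy-14,15,16-trinor-labdan-13-oic acid N-methoxy-N-methylamide | O[C@H]1CC[C@@]2(C)[C@@H](CC[C@@H](C)[C@]2(O)CCC(=O)N(C)OC)C1(C)C
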